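**Design of a three-step synthesis of 1-(2,3,6-tribromo-4,5-dihydroxybenzyl)pyrrolidin-2-one (7)**

Compound numbers used throughout: aldehyde 1, amino ester hydrochloride 2, secondary amino ester 3 (transient), dibromophenol lactam 4, bromocatechol lactam 5, dibromocatechol lactam 6 (transient), target 7.

## The problem

Target 7 is a pyrrolidin-2-one whose nitrogen is joined through a single methylene group to a benzene ring with no free position. Counting from the benzylic carbon as C1, the ring carries bromine at C2, hydroxyl at C3 and C4, and bromine at C5 and C6. There is one ring-to-ring link (N–CH2–C1) and no stereocentre, so the whole task is regiochemical: five heteroatom substituents must be placed on one arene in the right order. The brominated catechol is the fragile part. In base and air it oxidises to the ortho-quinone, it chelates metals, and its C–Br bonds do not survive hydrogenolysis or organometallic reagents. The benzylic C–N bond lies para to the C4 hydroxyl, so strong acid or an aggressive electrophile can cleave it through a quinone methide or by ipso attack at C1. The lactam is robust but would open in hot concentrated hydroxide. The enabling feature is that the C3 hydroxyl occupies a position that holds bromine in a mirror-symmetric 3,5-dibromo-4-hydroxybenzyl ring. Exchanging one of the two equivalent bromines for oxygen gives the catechol with bromine left at C5. The new C3 hydroxyl is then ortho to C2 and para to C6, the two carbons that still need bromine.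

## Retrosynthesis

**7 back to 5.** The C2–Br and C6–Br bonds are cut, leaving bromocatechol 5. Bromination is placed last because C2 and C6 are then the only unsubstituted ring carbons, so no regiochemical choice remains. Both are activated by the C3 hydroxyl, and the C5 bromine and the benzylic group direct to the same two carbons. The first bromine should enter para to the C3 hydroxyl and give dibromide 6, which takes the second bromine at C2 in the same flask. Cutting any other C–Br bond first would require bromination meta to a hydroxyl. The forward reaction must substitute the ring twice without oxidising the catechol or attacking C1.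

**5 back to 4.** The C3–O bond is cut and replaced by C3–Br, which gives the mirror-symmetric dibromophenol 4. This cut turns an unsymmetrical trisubstituted pattern into a symmetric one, so the position of the oxygen need not be controlled, only the number of exchanges. The exchange is placed on the lactam rather than on aldehyde 1 because a catechol aldehyde would be harder to carry through a reductive amination and hot hydroxide would attack the formyl group. It is placed before the final brominations because in 4 the carbons C2 and C6 are meta to the only hydroxyl and not activated, and because a ring with three bromines would offer copper three different C–Br bonds. The forward reaction is a copper-catalysed hydroxylation that must stop after one exchange.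

**4 back to 1 and 2.** The N–CH2 bond and the lactam N–C(=O) bond are cut, leaving 3,5-dibromo-4-hydroxybenzaldehyde 1 and methyl 4-aminobutanoate hydrochloride 2. In the forward direction they combine by reductive amination to the secondary amino ester 3, which closes to the five-membered lactam with loss of methanol. This is preferred to alkylating a preformed lactam nitrogen with a para-hydroxybenzyl halide, which would need phenol protection and a halide prone to quinone methide formation. Both 1 and 2 are inexpensive, and 1 already holds the two bromines in the symmetric arrangement the key step needs.

## Roads not taken

**Alternative 1:** The cut is the C3=C4 bond of an unsaturated lactam. In the forward direction N-allyl-N-(2,3,6-tribromo-4,5-dimethoxybenzyl)acrylamide A1 would cyclise with second-generation Grubbs catalyst to the unsaturated lactam A2.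
- Merits: ring-closing metathesis of N-allyl acrylamides to five-membered unsaturated lactams is dependable. The arene is finished and protected as its dimethyl ether beforehand, so no free catechol meets base, copper or bromine.
- Weak points: the ring being built is a plain pyrrolidinone that can be bought in open-chain form. A1 needs a fully brominated dimethoxybenzylamine followed by allylation and acryloylation. The alkene of A2 must then be reduced without touching three aryl C–Br bonds, which rules out ordinary palladium hydrogenation, and two methyl ethers must be cleaved.
- Comparison: this road would be at least twice as long as the chosen three steps. Its real advantage is that it avoids exposing a free catechol to basic copper conditions. The chosen plan sets against this its brevity, oxygen-free handling of 5, and a fallback through methyl ethers.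

**Alternative 2:** The cut is both bonds of the benzylic carbon at once. In the forward direction 3,6-dibromocatechol A3, pyrrolidin-2-one A4 and formaldehyde A5 would combine in strong acid through an N-acyliminium ion to give 1-(2,5-dibromo-3,4-dihydroxybenzyl)pyrrolidin-2-one A6. One bromination at the last open carbon would then give 7.
- Merits: it is the most convergent option, two steps from A3, so in step count it is equal to or better than the chosen plan. The symmetry of A3 means the first substitution gives one regioisomer.
- Weak points: A3 is not a commodity, because direct bromination of catechol goes to the 4,5-positions, so the true step count is higher. The two open carbons of A3 are equivalent and each is para to a hydroxyl, so a second amidoalkylation competes, and the first benzylic substituent activates the ring further. Phenols and A5 in strong acid also give diarylmethane oligomers. The electrophile must attack a ring carrying two deactivating bromines.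
- Comparison: the chosen plan is one step longer on paper. It sets against this cheap starting materials, a benzylic carbon already in place in 1, and a single risky step that has a direct precedent on ortho-bromophenols.

**Alternative 3:** The cut is the two N–C bonds of the lactam ring. In the forward direction 1-(azidomethyl)-2,3,6-tribromo-4,5-dimethoxybenzene A7 would add to TiCl4-activated cyclobutanone A8 and rearrange with nitrogen extrusion to the dimethyl ether lactam A9. Cleavage of the methyl ethers would finish the synthesis.
- Merits: the strained four-membered ketone is a good partner for intermolecular azide Schmidt reactions, and its symmetry removes any question of which carbon migrates. The catechol stays protected until the end.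
- Weak points: like Alternative 1 it builds a commodity ring by elaborate means. A7 needs several steps and carries an azide hazard. Benzylic azides under Lewis acid can rearrange by aryl or hydride shift to iminium ions and give Mannich-type products. The azide, flanked by two ortho bromines on an electron-poor ring, is a hindered and weak nucleophile.
- Comparison: this road is longer and rests on a less predictable key step. It is better only in avoiding the mono-selectivity question and the free catechol under basic conditions, which the chosen plan answers with symmetry, limited hydroxide and oxygen exclusion.

Key step: step 2

Remark on the chemistry: compounds 1 and 2 are taken to be commercially available, and the arene is numbered from the benzylic carbon (C1) as in the first section.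

## Route

Step 1
Reactants: 1 3,5-dibromo-4-hydroxybenzaldehyde; 2 methyl 4-aminobutanoate hydrochloride
Product: 4 1-(3,5-dibromo-4-hydroxybenzyl)pyrrolidin-2-one, via secondary amino ester 3 (not isolated)
Conditions: Et3N (1.2 equiv), AcOH (1 equiv), NaBH(OAc)3 (1.5 equiv), ClCH2CH2Cl/THF, rt; then Et3N (2 equiv), toluene, 110 °C
Reagents that add atoms: none
Why: Reductive amination, in which NaBH(OAc)3 reduces the iminium ion but not the aldehyde or the ester, gives amino ester 3, which closes by 5-exo-trig lactamization with loss of methanol on heating. The added Et3N takes up the acidic phenol so that the amine of 3 stays free to attack the ester, and a small excess of 2 limits double benzylation.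

Step 2
Reactants: 4 1-(3,5-dibromo-4-hydroxybenzyl)pyrrolidin-2-one
Product: 5 1-(3-bromo-4,5-dihydroxybenzyl)pyrrolidin-2-one
Conditions: CuI (10 mol%), 8-hydroxyquinoline (20 mol%), KOH (3.0 equiv), degassed DMSO/H2O 1:1, 100 °C, argon; then aq HCl, Na2S2O4
Reagents that add atoms: potassium hydroxide (KOH), [K+].[OH-]
Why: KOH converts 4 into its phenoxide, and the 8-hydroxyquinoline-bound monovalent copper hydroxide, held close by that phenoxide, adds oxidatively into the neighbouring C3–Br bond to give an aryl trivalent copper hydroxide, from which reductive elimination forms the C3–O bond and returns monovalent copper. The closest known reaction type is the Ullmann-type copper-mediated hydroxylation of ortho-bromophenols to catechols (bromovanillin to hydroxyvanillin) and its ligand-accelerated catalytic forms in aqueous DMSO. No ring closes and no stereocentre is formed. The selectivity needed is one exchange out of two, and because 4 has a mirror plane through C1 and C4 its two bromines are equivalent, so the first exchange can give only 5. A second exchange is held back because the catecholate of 5 is more electron-rich than the phenoxide of 4, which slows oxidative addition, and because the three equivalents of KOH are taken up by the phenol of 4, the exchange itself and the second phenoxide of 5, so free hydroxide runs low as 5 builds up. The N-alkyl lactam should withstand this amount of hydroxide at 100 °C, and exclusion of oxygen with an acidic Na2S2O4 quench should keep the catechol from oxidising to the ortho-quinone.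

Step 3
Reactants: 5 1-(3-bromo-4,5-dihydroxybenzyl)pyrrolidin-2-one
Product: 7 1-(2,3,6-tribromo-4,5-dihydroxybenzyl)pyrrolidin-2-one, via dibromocatechol lactam 6 (not isolated)
Conditions: Br2 (2.1 equiv), AcOH, 15 °C to rt, dark; then aq NaHSO3
Reagents that add atoms: bromine (Br2), BrBr
Why: Electrophilic aromatic bromination, in which the C3 hydroxyl directs to C6 (para, giving 6 first) and then to C2 (ortho), with the C5 bromine and the benzylic group directing to the same two carbons. These are the only unsubstituted ring positions, so two equivalents of Br2 can lead only to 7. The NaHSO3 quench removes excess Br2 and returns any ortho-quinone to the catechol.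

## Compound list

1 | 3,5-dibromo-4-hydroxybenzaldehyde | O=Cc1cc(Br)c(O)c(Br)c1 | starting material
2 | methyl 4-aminobutanoate hydrochloride | COC(=O)CCCN.Cl | starting material
3 | methyl 4-[(3,5-dibromo-4-hydroxybenzyl)amino]butanoate | COC(=O)CCCNCc1cc(Br)c(O)c(Br)c1 | intermediate
4 | 1-(3,5-dibromo-4-hydroxybenzyl)pyrrolidin-2-one | O=C1CCCN1Cc1cc(Br)c(O)c(Br)c1 | intermediate
5 | 1-(3-bromo-4,5-dihydroxybenzyl)pyrrolidin-2-one | O=C1CCCN1Cc1cc(O)c(O)c(Br)c1 | intermediate
6 | 1-(2,3-dibromo-4,5-dihydroxybenzyl)pyrrolidin-2-one | O=C1CCCN1Cc1cc(O)c(O)c(Br)c1Br | intermediate
7 | 1-(2,3,6-tribromo-4,5-dihydroxybenzyl)pyrrolidin-2-one | O=C1CCCN1Cc1c(Br)c(O)c(O)c(Br)c1Br | target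

## Step count and risk

Total step count: 3. Longest linear sequence: 3 steps (1 to 4 to 5 to 7).

**Step 2 (key step).** The most likely failures are:
- a second copper-mediated exchange on the product, since 5 still has a phenoxide next to its remaining bromine;
- oxidative breakdown of the catecholate by traces of oxygen in the presence of copper;
- reductive loss of bromine;
- stalling of the catalyst as the catecholate binds copper.

The fallback gives up the desymmetrization and buys the C3 oxygen. It sets out from amino ester hydrochloride 2, which is combined with commercially available 3-bromo-4-hydroxy-5-methoxybenzaldehyde F1 under the conditions of step 1. This passes through methyl 4-[(3-bromo-4-hydroxy-5-methoxybenzyl)amino]butanoate F2 to 1-(3-bromo-4-hydroxy-5-methoxybenzyl)pyrrolidin-2-one F3. The methyl ether of F3 is then cleaved with BBr3 in CH2Cl2 (−78 °C to rt), which returns the route at catechol 5 at the cost of one extra step.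

**Step 3.** Br2 may oxidise the catechol to the ortho-quinone instead of substituting the ring. It may attack C1, which is para to the C4 hydroxyl, with loss of the lactam-bearing methylene group. The reaction may also stop at 6 because C2, flanked by the benzylic group and a hydroxyl, is the slower position. The fallback sets out from 5 and masks the catechol before bromination:
- methylation with MeI and K2CO3 in DMF gives 1-(3-bromo-4,5-dimethoxybenzyl)pyrrolidin-2-one F4;
- excess Br2 with catalytic Fe powder in warm AcOH leads through 1-(2,3-dibromo-4,5-dimethoxybenzyl)pyrrolidin-2-one F5 to 1-(2,3,6-tribromo-4,5-dimethoxybenzyl)pyrrolidin-2-one F6;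
- BBr3 in CH2Cl2 cleaves both ethers and returns the route at 7.

The dimethyl ether cannot be oxidised to a quinone and is far less prone to ipso cleavage.

**Step 1.** Iminium formation may be slow because the acidic phenol, once deprotonated, lowers the electrophilicity of the aldehyde. Free methyl 4-aminobutanoate may cyclise on itself before it condenses. Amino ester 3 may resist ring closure if it sits as an internal ammonium phenoxide salt. The fallback sets out from aldehyde 1 and makes the N–CH2 bond by substitution instead of reductive amination. Reduction with NaBH4 in MeOH gives 2,6-dibromo-4-(hydroxymethyl)phenol F7. Heating F7 in excess pyrrolidin-2-one F8 with catalytic p-toluenesulfonic acid should ionise the para-hydroxybenzyl alcohol to its quinone methide, which the lactam nitrogen captures. This returns the route at 4.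

## Further compounds

F1 | step 2 | 3-bromo-4-hydroxy-5-methoxybenzaldehyde | COc1cc(C=O)cc(Br)c1O
F2 | step 2 | methyl 4-[(3-bromo-4-hydroxy-5-methoxybenzyl)amino]butanoate | COC(=O)CCCNCc1cc(Br)c(O)c(OC)c1
F3 | step 2 | 1-(3-bromo-4-hydroxy-5-methoxybenzyl)pyrrolidin-2-one | COc1cc(CN2CCCC2=O)cc(Br)c1O
F4 | step 3 | 1-(3-bromo-4,5-dimethoxybenzyl)pyrrolidin-2-one | COc1cc(CN2CCCC2=O)cc(Br)c1OC
F5 | step 3 | 1-(2,3-dibromo-4,5-dimethoxybenzyl)pyrrolidin-2-one | O=C1CCCN1Cc1cc(OC)c(OC)c(Br)c1Br
F6 | step 3 | 1-(2,3,6-tribromo-4,5-dimethoxybenzyl)pyrrolidin-2-one | O=C1CCCN1Cc1c(Br)c(OC)c(OC)c(Br)c1Br
F7 | step 1 | 2,6-dibromo-4-(hydroxymethyl)phenol | OCc1cc(Br)c(O)c(Br)c1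
F8 | step 1 | pyrrolidin-2-one | O=C1CCCN1
A1 | alternative 1 | N-allyl-N-(2,3,6-tribromo-4,5-dimethoxybenzyl)acrylamide | C=CC(=O)N(CC=C)Cc1c(Br)c(OC)c(OC)c(Br)c1Br
A2 | alternative 1 | 1-(2,3,6-tribromo-4,5-dimethoxybenzyl)-1,5-dihydro-2H-pyrrol-2-one | O=C1C=CCN1Cc1c(Br)c(OC)c(OC)c(Br)c1Br
A3 | alternative 2 | 3,6-dibromobenzene-1,2-diol (3,6-dibromocatechol) | Oc1c(Br)ccc(Br)c1O
A4 | alternative 2 | pyrrolidin-2-one | O=C1CCCN1
A5 | alternative 2 | formaldehyde | C=O
A6 | alternative 2 | 1-(2,5-dibromo-3,4-dihydroxybenzyl)pyrrolidin-2-one | O=C1CCCN1Cc1cc(Br)c(O)c(O)c1Br
A7 | alternative 3 | 1-(azidomethyl)-2,3,6-tribromo-4,5-dimethoxybenzene | [N-]=[N+]=NCc1c(Br)c(OC)c(OC)c(Br)c1Br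
A8 | alternative 3 | cyclobutanone | O=C1CCC1
A9 | alternative 3 | 1-(2,3,6-tribromo-4,5-dimethoxybenzyl)pyrrolidin-2-one | O=C1CCCN1Cc1c(Br)c(OC)c(OC)c(Br)c1Br
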